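## Retrosynthetic overview

- Target 8 ⇒ indole 3 + cyclic C-acyl ketimine 7 (cut C2–C3′, aza-Friedel–Crafts).
- 7 ⇒ open α-keto ketimine 6 by cutting N1–C7a (intramolecular SNAr on a 2-fluorophenyl ketone); 6 ⇒ α-azido ketone 5 by adding back N2, so the azide is both the N1 source and the internal oxidant.
- 5 ⇒ carbinol 4 ⇒ arylglyoxal 2 + indole 3; 2 ⇒ 2′-fluoroacetophenone 1.
- Enabling feature: C2 lies between N1 and the C3 ketone, and C3 is bonded to C3a, ortho to C7a of the benzo ring (ring A). The C3 carbonyl therefore acidifies C2–H (N2 loss), activates C7a–F toward the C2 nitrogen, and makes C2=N1 of 7 electrophilic for the second indole.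
- Ring order: both indole units are bought; the five-membered nitrogen ring of the indoxyl (ring B) is the only ring made, last, in step 4.

Key step: step 4

Remark on the chemistry: glyoxal 2 is drawn as the free aldehyde but is handled as its hydrate, which reacts in the same way. Compounds 4 and 5 are racemic; their single stereocenter disappears in step 4, and the target is achiral.

## Route

Step 1
Reactants: 1 1-(2-fluorophenyl)ethan-1-one (2′-fluoroacetophenone)
Product: 2 2-(2-fluorophenyl)-2-oxoacetaldehyde
Conditions: SeO2 (1.2 equiv), 1,4-dioxane/H2O 20:1, reflux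
Reagents that add atoms: selenium dioxide, O=[Se]=O
Why: Riley oxidation of an enolisable aryl methyl ketone to the α-keto aldehyde; the aryl fluoride is inert to SeO2.

Step 2
Reactants: 2 2-(2-fluorophenyl)-2-oxoacetaldehyde (1.2 equiv); 3 1H-indole
Product: 4 1-(2-fluorophenyl)-2-hydroxy-2-(1H-indol-3-yl)ethan-1-one (racemic)
Conditions: EtOH/H2O 1:1, 25 °C, no catalyst
Reagents that add atoms: none
Why: Uncatalysed Friedel–Crafts hydroxyalkylation, in which indole C3 adds to the aldehyde carbon (the most electrophilic carbonyl of the glyoxal) and, without acid, the carbinol should not ionise for a second addition; the new carbinol stereocenter is formed racemic and is erased in step 4.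

Step 3
Reactants: 4 1-(2-fluorophenyl)-2-hydroxy-2-(1H-indol-3-yl)ethan-1-one
Product: 5 2-azido-1-(2-fluorophenyl)-2-(1H-indol-3-yl)ethan-1-one (racemic)
Conditions: TMSN3 (2 equiv), In(OTf)3 (5 mol %), CH2Cl2, −20 → 0 °C
Reagents that add atoms: azidotrimethylsilane, C[Si](C)(C)N=[N+]=[N-]
Why: Lewis-acid-catalysed SN1 azidation of an indol-3-ylcarbinol, in which the indole nitrogen assists ionisation to the 3-alkylideneindoleninium ion and azide captures it at the exocyclic carbon; the product is racemic and its stereocenter is erased in step 4.

Step 4
Reactants: 5 2-azido-1-(2-fluorophenyl)-2-(1H-indol-3-yl)ethan-1-one; 3 1H-indole (1.5 equiv, added in the second stage)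
Product: 8 2,2-bis(1H-indol-3-yl)-1,2-dihydro-3H-indol-3-one, via ketimine 6 (not isolated), via 2-(1H-indol-3-yl)-3H-indol-3-one 7 (not isolated)
Conditions: Cs2CO3 (2.5 equiv), DMSO (0.05 M), 25 °C then 100 °C; then indole, AcOH (equal volume), 25–50 °C
Reagents that add atoms: none
Why: Proposed new method: Cs2CO3 removes the C2–H of 5, acidified by the C3 carbonyl, and the enolate expels N2 to give ketimine 6 as its cesium salt (the known base-induced denitrogenation of α-azido ketones), so the nitrogen is fixed on C2 and C2 reaches the imine level without an external oxidant. On heating, this nitrogen attacks C7a of ring A, which carries fluoride ortho to the C3 carbonyl, and fluoride leaves from the carbonyl-stabilised σ-adduct: an intramolecular SNAr that forms N1–C7a and closes the five-membered ring B in a 5-exo-trig addition–elimination mode to give 7. The closest known reaction types are the SNAr ring closures of 2-fluoroaryl ketone hydrazones to indazoles and of 2-fluoroaryl ketoximes to 1,2-benzisoxazoles; what is new is an α-keto ketimine nitrogen, generated from an azide, as the nucleophile. After acidification with AcOH the C-acyl imine 7 is protonated and indole adds through C3 to C2 (aza-Friedel–Crafts addition, a known reaction of 2-substituted 3H-indol-3-ones), which builds the quaternary carbon. No stereocenter is created, since C2 ends with two identical indol-3-yl groups, and the racemic center of 5 is erased when 6 forms. The selectivity needed is ring closure by the C2 nitrogen ahead of intermolecular reactions: the indole nitrogen of 6 cannot reach C7a, closure gives an unstrained five-membered ring, free indole is withheld until fluoride is consumed so that it cannot be N-arylated, and in acid indole reacts through C3 at C2 of 7, the only electrophilic carbon.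

## Compound list

1 | 1-(2-fluorophenyl)ethan-1-one | CC(=O)c1ccccc1F | starting material
2 | 2-(2-fluorophenyl)-2-oxoacetaldehyde (handled as its hydrate) | O=CC(=O)c1ccccc1F | intermediate
3 | 1H-indole | c1ccc2[nH]ccc2c1 | starting material
4 | 1-(2-fluorophenyl)-2-hydroxy-2-(1H-indol-3-yl)ethan-1-one (racemic) | O=C(c1ccccc1F)C(O)c1c[nH]c2ccccc12 | intermediate
5 | 2-azido-1-(2-fluorophenyl)-2-(1H-indol-3-yl)ethan-1-one (racemic) | O=C(c1ccccc1F)C(N=[N+]=[N-])c1c[nH]c2ccccc12 | intermediate
6 | 1-(2-fluorophenyl)-2-imino-2-(1H-indol-3-yl)ethan-1-one (present as its cesium salt) | N=C(C(=O)c1ccccc1F)c1c[nH]c2ccccc12 | intermediate (not isolated)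
7 | 2-(1H-indol-3-yl)-3H-indol-3-one | O=C1C(c2c[nH]c3ccccc23)=Nc2ccccc12 | intermediate (not isolated)
8 | 2,2-bis(1H-indol-3-yl)-1,2-dihydro-3H-indol-3-one (2,2-bis(3′-indolyl)indoxyl) | O=C1c2ccccc2NC1(c1c[nH]c2ccccc12)c1c[nH]c2ccccc12 | target

## Step count and risks

Total step count: 4. Longest linear sequence: 4 steps (1 → 2 → 4 → 5 → 8).

Steps most likely to fail:

1. Step 4 (proposed new method). The ketimine anion may be consumed by intermolecular condensation, or the azide may be lost from C2 through the indole nitrogen, before fluoride is displaced. The approach of the sp2 nitrogen to C7a may also be too slow at a tolerable temperature. The fallback uses known chemistry and sets out from azide 5. Staudinger reduction (PPh3, THF/H2O, 25 °C) should give 2-amino-1-(2-fluorophenyl)-2-(1H-indol-3-yl)ethan-1-one F1. Intramolecular SNAr amination of the 2-fluorophenyl ketone by the sp3 amine (K2CO3, DMSO, 90 °C, argon) should close N1–C7a to 2-(1H-indol-3-yl)-1,2-dihydro-3H-indol-3-one F2. Aerobic dehydrogenation of this 2-monosubstituted indoxyl (O2, AcOH, 25 °C) should give 7, where the route is rejoined (indole, AcOH, to 8).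

2. Step 3. After ionisation the indoleninium cation may be captured by the indole C3 of a second molecule (oligomerisation) instead of by azide, or the azide may lose N2 prematurely on the Lewis acid. The fallback sets out from carbinol 4 and brings nitrogen in by carbonyl condensation instead of substitution. Oxidation (2-iodoxybenzoic acid, EtOAc, 70 °C) should give 1-(2-fluorophenyl)-2-(1H-indol-3-yl)ethane-1,2-dione F3. Treatment with NH3 (7 M in MeOH, 25 °C) and then Cs2CO3/DMSO should condense reversibly at either carbonyl; only the imine at the indolyl-bearing carbon can cyclise, so the sequence returns to the route at ketimine 6.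

3. Step 2. The carbinol may ionise and take up a second indole (over-alkylation), or an α-ketol shift may move the carbonyl next to the indole. The fallback sets out from indole 3 and makes the C–C bond by acylation. Oxalyl chloride (Et2O, 0 °C) should give 2-(1H-indol-3-yl)-2-oxoacetyl chloride F4. MeNHOMe·HCl with K2CO3 (CH2Cl2/H2O) should give N-methoxy-N-methyl-2-(1H-indol-3-yl)-2-oxoacetamide F5. 2-Fluorophenyllithium (from 1-bromo-2-fluorobenzene and nBuLi, THF, −78 °C, 2.2 equiv) should add to the amide carbonyl to give dione F3. From there the fallback for step 3 is followed, returning to the route at ketimine 6.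

Further compounds
F1 | step 4 | 2-amino-1-(2-fluorophenyl)-2-(1H-indol-3-yl)ethan-1-one | NC(C(=O)c1ccccc1F)c1c[nH]c2ccccc12
F2 | step 4 | 2-(1H-indol-3-yl)-1,2-dihydro-3H-indol-3-one | O=C1C(c2c[nH]c3ccccc23)Nc2ccccc12
F3 | step 3 | 1-(2-fluorophenyl)-2-(1H-indol-3-yl)ethane-1,2-dione | O=C(C(=O)c1c[nH]c2ccccc12)c1ccccc1F
F4 | step 2 | 2-(1H-indol-3-yl)-2-oxoacetyl chloride | O=C(Cl)C(=O)c1c[nH]c2ccccc12
F5 | step 2 | N-methoxy-N-methyl-2-(1H-indol-3-yl)-2-oxoacetamide | CON(C)C(=O)C(=O)c1c[nH]c2ccccc12
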